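Everything rests on the C1–C10 bond. Ring B of the drimane core carries oxygen at C6 and C9 (1,4-related) and one-carbon branches at C8 and C10. It therefore maps onto a 2,6-dimethylhydroquinone monomethyl ether, in which the quaternary, methyl-bearing C10 next to oxygenated C9 is simply the ortho carbon of a phenol. One palladium-catalysed asymmetric allylic dearomatisation forms C1–C10, closes ring A, creates the C10 stereocentre and leaves C9 (ketone) and C6 (enol ether) differentiated. The precursor is an achiral phenol whose C5 carries a CMe2–CH=CH–CH2OCO2Me chain with Z geometry. C5, C9 and C6 are later set under control by C10.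

Key step: step 10

Remark (numbering): drimane numbering is used for all intermediates, the aromatic ones included. Arene carbons are C5–C10, the benzylic CMe2 is C4, the chain is C3, C2, C1, C11 is the carbon added to C9, and C12 is the methyl group on C8.
Remark (precursor design): C6 is para to the phenol oxygen and as close to the chain as C10, so its methoxy group does not block it; C10 against C6 is treated as the selectivity that the key step must deliver. The C9 hydroxyl stays silylated until the carbonate is in place, because neither O-methylation at C6 nor carbonate formation would otherwise be selective.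
Remark (ligand): no reliable model predicts the sense of induction for this substrate. The (R,R)-ligand is written; should it favour the (R)-dienone, the equally available (S,S)-ligand is used.
Remark (target): the 11-acid/12-aldehyde can in principle close to a 12-hydroxy-11,12-olide; the open form given is taken as the target.

Step 1
Reactants: 1 isobutyraldehyde; 2 morpholine; 3 2,6-dimethyl-1,4-benzoquinone
Product: 5 (±)-3,3,4,6-tetramethyl-2-(morpholin-4-yl)-2,3-dihydro-1-benzofuran-5-ol, via enamine 4 (not isolated)
Conditions: 1 + 2, toluene, reflux, Dean–Stark; then 3, toluene, 0 °C → rt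
Reagents that add atoms: none
Why: Enamine formation followed by the known enamine–quinone annulation (Michael addition of the enamine β-carbon to the free quinone CH, aromatisation, closure of the neighbouring OH onto the iminium carbon) forges the crowded C4–C5 bond at or below room temperature, gives a single regioisomer because both free quinone positions are equivalent, and ties up O6 in the ring so that only the C9 hydroxyl is free; the racemic aminal carbon (C3) becomes achiral again in step 3.

Step 2
Reactants: 5 (±)-3,3,4,6-tetramethyl-2-(morpholin-4-yl)-2,3-dihydro-1-benzofuran-5-ol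
Product: 6 (±)-5-(tert-butyldimethylsilyloxy)-3,3,4,6-tetramethyl-2-(morpholin-4-yl)-2,3-dihydro-1-benzofuran
Conditions: TBSCl, imidazole, DMF, rt → 40 °C
Reagents that add atoms: tert-butyldimethylsilyl chloride, CC(C)(C)[Si](C)(C)Cl
Why: Routine silylation of the only free hydroxyl group, whose two ortho methyl groups then shield the Si–O bond through the acidic, basic and hydride steps up to step 8.

Step 3
Reactants: 6 (±)-5-(tert-butyldimethylsilyloxy)-3,3,4,6-tetramethyl-2-(morpholin-4-yl)-2,3-dihydro-1-benzofuran
Product: 8 4-(tert-butyldimethylsilyloxy)-2-(1-hydroxy-2-methylpropan-2-yl)-3,5-dimethylphenol, via lactol 7 (not isolated)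
Conditions: 1 M HCl, THF, rt; extractive work-up; NaBH4, EtOH, 0 °C → rt
Reagents that add atoms: water, O
Why: Aqueous acid hydrolyses the N,O-acetal to the lactol, and NaBH4 drains the small share of open hydroxy aldehyde irreversibly, which releases O6 as a phenol and C3 as a neopentyl-type alcohol, two groups that are easy to tell apart.

Step 4
Reactants: 8 4-(tert-butyldimethylsilyloxy)-2-(1-hydroxy-2-methylpropan-2-yl)-3,5-dimethylphenol
Product: 9 2-[3-(tert-butyldimethylsilyloxy)-6-methoxy-2,4-dimethylphenyl]-2-methylpropan-1-ol
Conditions: MeI, K2CO3, acetone, reflux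
Reagents that add atoms: iodomethane, CI
Why: Williamson ether synthesis in which K2CO3 deprotonates only the phenol, so that C6–OMe is installed without touching the primary alcohol or the silyl ether.

Step 5
Reactants: 9 2-[3-(tert-butyldimethylsilyloxy)-6-methoxy-2,4-dimethylphenyl]-2-methylpropan-1-ol
Product: 10 2-[3-(tert-butyldimethylsilyloxy)-6-methoxy-2,4-dimethylphenyl]-2-methylpropanal
Conditions: Dess–Martin periodinane, CH2Cl2, 0 °C → rt
Reagents that add atoms: none
Why: Dess–Martin oxidation stops cleanly at the aldehyde, which has no α-hydrogen and therefore can neither enolise nor epimerise.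

Step 6
Reactants: 10 2-[3-(tert-butyldimethylsilyloxy)-6-methoxy-2,4-dimethylphenyl]-2-methylpropanal
Product: 11 methyl (Z)-4-[3-(tert-butyldimethylsilyloxy)-6-methoxy-2,4-dimethylphenyl]-4-methylpent-2-enoate
Conditions: (CF3CH2O)2P(O)CH2CO2Me, KN(SiMe3)2, 18-crown-6, THF, −78 °C
Reagents that add atoms: methyl bis(2,2,2-trifluoroethyl) phosphonoacetate, COC(=O)CP(=O)(OCC(F)(F)F)OCC(F)(F)F
Why: Still–Gennari modification of the Horner–Wadsworth–Emmons reaction, in which the electron-poor trifluoroethyl phosphonate makes elimination from the kinetic adduct fast and irreversible and thus delivers the Z-enoate that adds C2 and C1.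

Step 7
Reactants: 11 methyl (Z)-4-[3-(tert-butyldimethylsilyloxy)-6-methoxy-2,4-dimethylphenyl]-4-methylpent-2-enoate
Product: 12 (Z)-4-[3-(tert-butyldimethylsilyloxy)-6-methoxy-2,4-dimethylphenyl]-4-methylpent-2-en-1-ol
Conditions: i-Bu2AlH (2.5 equiv), CH2Cl2, −78 °C; aq. potassium sodium tartrate
Reagents that add atoms: none
Why: Low-temperature 1,2-reduction of the enoate with i-Bu2AlH gives the allylic alcohol with retention of the Z geometry, and the aryl silyl ether is inert.

Step 8
Reactants: 12 (Z)-4-[3-(tert-butyldimethylsilyloxy)-6-methoxy-2,4-dimethylphenyl]-4-methylpent-2-en-1-ol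
Product: 13 (Z)-4-[3-(tert-butyldimethylsilyloxy)-6-methoxy-2,4-dimethylphenyl]-4-methylpent-2-en-1-yl methyl carbonate
Conditions: ClCO2Me, pyridine, CH2Cl2, 0 °C
Reagents that add atoms: methyl chloroformate, COC(=O)Cl
Why: Acylation of the primary allylic alcohol with a chloroformate, unambiguous because the phenol is still silylated.

Step 9
Reactants: 13 (Z)-4-[3-(tert-butyldimethylsilyloxy)-6-methoxy-2,4-dimethylphenyl]-4-methylpent-2-en-1-yl methyl carbonate
Product: 14 (Z)-4-(3-hydroxy-6-methoxy-2,4-dimethylphenyl)-4-methylpent-2-en-1-yl methyl carbonate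
Conditions: Bu4NF, AcOH, THF, 0 °C
Reagents that add atoms: none
Why: Fluoride cleaves the aryl silyl ether within minutes because phenoxide is a good leaving group on silicon, and acetic acid protonates the phenoxide at once so that the allylic carbonate is not transesterified.

Step 10
Reactants: 14 (Z)-4-(3-hydroxy-6-methoxy-2,4-dimethylphenyl)-4-methylpent-2-en-1-yl methyl carbonate
Product: 15 (8aS)-4-methoxy-2,5,5,8a-tetramethyl-8,8a-dihydronaphthalen-1(5H)-one (C9 ketone; C6 methyl enol ether; C2=C3 alkene in ring A; 10β-methyl)
Conditions: Pd2(dba)3·CHCl3 (2.5 mol %), N,N'-[(1R,2R)-cyclohexane-1,2-diyl]bis[2-(diphenylphosphanyl)benzamide] (7.5 mol %), CH2Cl2 (0.01 M), argon, 0 °C → rt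
Reagents that add atoms: none
Why: Proposed new method: zerovalent palladium ionises the Z-allylic carbonate with loss of CO2 to the anti-configured π-allyl complex and methoxide, the methoxide deprotonates the C9 phenol, and the phenolate attacks the unsubstituted allyl terminus C1 through its ortho carbon C10 on the face away from the metal (outer-sphere Tsuji–Trost alkylation), which gives the 2,4-dienone. The closest known reaction types are the palladium-catalysed intramolecular allylic dearomatisation of para-tethered phenols to spirodienones and the intermolecular asymmetric allylic dearomatisation of 1-alkyl-2-naphthols at the alkyl-bearing ortho carbon; new is the combination, a chain on the neighbouring ring carbon C5 that leads to a fused ring. Ring A closes by attack on the distal allyl terminus (6-endo with respect to the allyl unit, enolexo with respect to the C9–C10 phenolate), which only the anti allyl can reach; the 4-exo alternative at C3 is prohibitive, anti-to-syn drift would need a Pd–C σ-bond at the neopentyl-type C3, and C4 has no hydrogen for β-elimination. C10 is the only new stereocentre: in the half-chair transition state the torsion about C5–C10 ties the arene face to the allyl face, the two diastereomeric π-allyl complexes exchange through the η1 form at the CH2 terminus without loss of the anti geometry, and the chiral pocket of the ligand, which handles anti-substituted (cycloalkenyl-type) allyl units well, lets one of them cyclise faster. The step needs C10 to win over oxygen, C8 and the para carbon C6: O-attack would give a meta-bridged eight-membered ether, C8 is out of reach, and C6, although as close to the chain as C10, bears the methoxy donor that lowers the HOMO coefficient at its own carbon, would lose that conjugation on attack, and would leave the C10 methyl group pressed in plane against the C4 gem-dimethyl group, a strain that attack at C10 releases. High dilution suppresses intermolecular O-allylation.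

Step 11
Reactants: 15 (8aS)-4-methoxy-2,5,5,8a-tetramethyl-8,8a-dihydronaphthalen-1(5H)-one
Product: 16 (8aS)-4-methoxy-2,5,5,8a-tetramethyl-6,7,8,8a-tetrahydronaphthalen-1(5H)-one
Conditions: H2 (1 atm), RhCl(PPh3)3 (10 mol %), toluene/EtOH, rt
Reagents that add atoms: none
Why: Homogeneous hydrogenation with RhCl(PPh3)3 selects by degree of substitution, so the unconjugated cis-disubstituted C2=C3 bond is saturated while the trisubstituted C7=C8 and the tetrasubstituted C5=C6 bonds of the dienone stay.

Step 12
Reactants: 16 (8aS)-4-methoxy-2,5,5,8a-tetramethyl-6,7,8,8a-tetrahydronaphthalen-1(5H)-one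
Product: 18 drima-7,9(11)-dien-6-one (5α-H; 10β-methyl), via triene 17 (not isolated)
Conditions: Ph3PCH3Br, KOt-Bu, THF, 0 °C → reflux; then 1 M HCl, THF, rt
Reagents that add atoms: methyltriphenylphosphonium bromide, C[P+](c1ccccc1)(c1ccccc1)c1ccccc1.[Br-]; water, O
Why: Wittig methylenation under the KOt-Bu conditions used for hindered ketones works on a carbonyl group that cannot enolise, and the acid quench protonates the trienol ether at C5, the only site that gives a methoxy-stabilised cation, so that hydrolysis yields the C6 ketone whose α-carbon C5 equilibrates to the more stable trans-decalin (5α-H, anti to the 10β-methyl group).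

Step 13
Reactants: 18 drima-7,9(11)-dien-6-one
Product: 19 9α,11-dihydroxydrim-7-en-6-one
Conditions: OsO4 (5 mol %), NMO, acetone/H2O, rt
Reagents that add atoms: N-methylmorpholine N-oxide, C[N+]1([O-])CCOCC1; water, O; OsO4 (catalytic oxygen carrier), O=[Os](=O)(=O)=O
Why: Upjohn dihydroxylation picks the terminal, more electron-rich γ,δ-double bond C9=C11 of the dienone and approaches from the α-face, opposite to the axial 10β-methyl group next to C9, which places the tertiary hydroxyl at 9α and C11 at 9β.

Step 14
Reactants: 19 9α,11-dihydroxydrim-7-en-6-one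
Product: 20 9α-hydroxy-6-oxodrim-7-en-11-al
Conditions: SO3·pyridine, DMSO, Et3N, CH2Cl2, 0 °C
Reagents that add atoms: none
Why: Parikh–Doering oxidation touches only the primary hydroxyl group and, unlike periodate-type oxidants, cannot cleave the glycol.

Step 15
Reactants: 20 9α-hydroxy-6-oxodrim-7-en-11-al
Product: 21 9α-hydroxy-6-oxodrim-7-en-11-oic acid
Conditions: NaClO2, NaH2PO4, 2-methyl-2-butene, t-BuOH/H2O, 0 °C → rt
Reagents that add atoms: sodium chlorite, [Na+].[O-]Cl=O
Why: Pinnick oxidation converts the hindered α-hydroxy aldehyde into the acid at buffered pH without affecting enone or tertiary alcohol, and the temperature is kept low because the product is a vinylogous β-keto acid.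

Step 16
Reactants: 21 9α-hydroxy-6-oxodrim-7-en-11-oic acid
Product: 22 tert-butyl 9α-hydroxy-6-oxodrim-7-en-11-oate
Conditions: Cl3CC(=NH)Ot-Bu, CH2Cl2/cyclohexane, rt
Reagents that add atoms: tert-butyl 2,2,2-trichloroacetimidate, CC(C)(C)OC(=N)C(Cl)(Cl)Cl
Why: Alkylative esterification, in which the acid protonates the imidate and captures the tert-butyl cation at oxygen, does not depend on access to the crowded C11 carbonyl carbon.

Step 17
Reactants: 22 tert-butyl 9α-hydroxy-6-oxodrim-7-en-11-oate
Product: 23 tert-butyl 6β,9α-dihydroxydrim-7-en-11-oate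
Conditions: NaBH4, CeCl3·7H2O, MeOH, −40 °C → 0 °C
Reagents that add atoms: none
Why: Luche reduction is 1,2-selective, and hydride arrives from the α-face because the β-face of C6 is covered by the axial 4β- and 10β-methyl groups, which gives the axial 6β-alcohol.

Step 18
Reactants: 23 tert-butyl 6β,9α-dihydroxydrim-7-en-11-oate
Product: 24 tert-butyl 6β,9α-dihydroxy-12-oxodrim-7-en-11-oate
Conditions: SeO2, 1,4-dioxane, 80 °C
Reagents that add atoms: selenium dioxide, O=[Se]=O
Why: Riley oxidation (ene reaction, then [2,3]-sigmatropic shift) takes a hydrogen from a carbon attached to the more substituted alkene terminus C8, and since C9 has none only C12 can react, the primary allylic alcohol being oxidised further to the enal under these conditions.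

Step 19
Reactants: 25 (2E,4E)-hexa-2,4-dienal; 26 malonic acid
Product: 28 (2E,4E,6E)-octa-2,4,6-trienoic acid, via dienylidenemalonic acid 27 (not isolated)
Conditions: pyridine, piperidine (cat.), 60 → 100 °C
Reagents that add atoms: none
Why: Doebner modification of the Knoevenagel condensation, in which decarboxylation of the alkylidenemalonic acid in pyridine gives the new double bond with E geometry and leaves the two existing E bonds untouched.

Step 20
Reactants: 24 tert-butyl 6β,9α-dihydroxy-12-oxodrim-7-en-11-oate; 28 (2E,4E,6E)-octa-2,4,6-trienoic acid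
Product: 30 tert-butyl 9α-hydroxy-6β-[(2E,4E,6E)-octa-2,4,6-trienoyloxy]-12-oxodrim-7-en-11-oate, via mixed anhydride 29 (not isolated)
Conditions: 28, 2,4,6-trichlorobenzoyl chloride, Et3N, toluene, rt; then 24, DMAP, rt → 40 °C
Reagents that add atoms: none
Why: Yamaguchi esterification, in which DMAP turns the mixed anhydride into an acylpyridinium ion reactive enough for the axial 6β-hydroxyl group, while the tertiary 9α-hydroxyl group is inert and the ketene pathway of an acid chloride, which would deconjugate the triene, is avoided.

Step 21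
Reactants: 30 tert-butyl 9α-hydroxy-6β-[(2E,4E,6E)-octa-2,4,6-trienoyloxy]-12-oxodrim-7-en-11-oate
Product: 31 ustusoic acid B
Conditions: CF3CO2H/CH2Cl2 (1:4), 0 °C → rt
Reagents that add atoms: none
Why: Acidolysis of the tert-butyl ester by alkyl–oxygen cleavage (loss of 2-methylpropene) spares the C6 ester, the enal and the tertiary alcohol, because cations at C6 or C9 would be destabilised by the formyl and carboxyl groups.

Compound list
1 | isobutyraldehyde | CC(C)C=O | starting material
2 | morpholine | C1COCCN1 | starting material
3 | 2,6-dimethyl-1,4-benzoquinone | CC1=CC(=O)C=C(C)C1=O | starting material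
4 | 4-(2-methylprop-1-en-1-yl)morpholine | CC(C)=CN1CCOCC1 | intermediate
5 | (±)-3,3,4,6-tetramethyl-2-(morpholin-4-yl)-2,3-dihydro-1-benzofuran-5-ol | Cc1cc2OC(N3CCOCC3)C(C)(C)c2c(C)c1O | intermediate
6 | (±)-5-(tert-butyldimethylsilyloxy)-3,3,4,6-tetramethyl-2-(morpholin-4-yl)-2,3-dihydro-1-benzofuran | Cc1cc2OC(N3CCOCC3)C(C)(C)c2c(C)c1O[Si](C)(C)C(C)(C)C | intermediate
7 | (±)-5-(tert-butyldimethylsilyloxy)-3,3,4,6-tetramethyl-2,3-dihydro-1-benzofuran-2-ol | Cc1cc2OC(O)C(C)(C)c2c(C)c1O[Si](C)(C)C(C)(C)C | intermediate
8 | 4-(tert-butyldimethylsilyloxy)-2-(1-hydroxy-2-methylpropan-2-yl)-3,5-dimethylphenol | Cc1cc(O)c(C(C)(C)CO)c(C)c1O[Si](C)(C)C(C)(C)C | intermediate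
9 | 2-[3-(tert-butyldimethylsilyloxy)-6-methoxy-2,4-dimethylphenyl]-2-methylpropan-1-ol | COc1cc(C)c(O[Si](C)(C)C(C)(C)C)c(C)c1C(C)(C)CO | intermediate
10 | 2-[3-(tert-butyldimethylsilyloxy)-6-methoxy-2,4-dimethylphenyl]-2-methylpropanal | COc1cc(C)c(O[Si](C)(C)C(C)(C)C)c(C)c1C(C)(C)C=O | intermediate
11 | methyl (Z)-4-[3-(tert-butyldimethylsilyloxy)-6-methoxy-2,4-dimethylphenyl]-4-methylpent-2-enoate | COC(=O)/C=C\C(C)(C)c1c(OC)cc(C)c(O[Si](C)(C)C(C)(C)C)c1C | intermediate
12 | (Z)-4-[3-(tert-butyldimethylsilyloxy)-6-methoxy-2,4-dimethylphenyl]-4-methylpent-2-en-1-ol | OC/C=C\C(C)(C)c1c(OC)cc(C)c(O[Si](C)(C)C(C)(C)C)c1C | intermediate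
13 | (Z)-4-[3-(tert-butyldimethylsilyloxy)-6-methoxy-2,4-dimethylphenyl]-4-methylpent-2-en-1-yl methyl carbonate | COC(=O)OC/C=C\C(C)(C)c1c(OC)cc(C)c(O[Si](C)(C)C(C)(C)C)c1C | intermediate
14 | (Z)-4-(3-hydroxy-6-methoxy-2,4-dimethylphenyl)-4-methylpent-2-en-1-yl methyl carbonate (key-step precursor) | COC(=O)OC/C=C\C(C)(C)c1c(OC)cc(C)c(O)c1C | intermediate
15 | (8aS)-4-methoxy-2,5,5,8a-tetramethyl-8,8a-dihydronaphthalen-1(5H)-one (key-step product, 10β-methyl) | COC1=C2C(C)(C)C=CC[C@]2(C)C(=O)C(C)=C1 | intermediate
16 | (8aS)-4-methoxy-2,5,5,8a-tetramethyl-6,7,8,8a-tetrahydronaphthalen-1(5H)-one | COC1=C2C(C)(C)CCC[C@]2(C)C(=O)C(C)=C1 | intermediate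
17 | 6-methoxydrima-5,7,9(11)-triene (10β-methyl) | COC1=C2C(C)(C)CCC[C@]2(C)C(=C)C(C)=C1 | intermediate
18 | drima-7,9(11)-dien-6-one (5α-H, 10β-methyl) | O=C1C=C(C)C(=C)[C@@]2(C)CCCC(C)(C)[C@H]12 | intermediate
19 | 9α,11-dihydroxydrim-7-en-6-one | O=C1C=C(C)[C@](O)(CO)[C@@]2(C)CCCC(C)(C)[C@H]12 | intermediate
20 | 9α-hydroxy-6-oxodrim-7-en-11-al | O=C1C=C(C)[C@](O)(C=O)[C@@]2(C)CCCC(C)(C)[C@H]12 | intermediate
21 | 9α-hydroxy-6-oxodrim-7-en-11-oic acid | O=C1C=C(C)[C@](O)(C(=O)O)[C@@]2(C)CCCC(C)(C)[C@H]12 | intermediate
22 | tert-butyl 9α-hydroxy-6-oxodrim-7-en-11-oate | O=C1C=C(C)[C@](O)(C(=O)OC(C)(C)C)[C@@]2(C)CCCC(C)(C)[C@H]12 | intermediate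
23 | tert-butyl 6β,9α-dihydroxydrim-7-en-11-oate | O[C@@H]1C=C(C)[C@](O)(C(=O)OC(C)(C)C)[C@@]2(C)CCCC(C)(C)[C@H]12 | intermediate
24 | tert-butyl 6β,9α-dihydroxy-12-oxodrim-7-en-11-oate | O[C@@H]1C=C(C=O)[C@](O)(C(=O)OC(C)(C)C)[C@@]2(C)CCCC(C)(C)[C@H]12 | intermediate
25 | (2E,4E)-hexa-2,4-dienal | C/C=C/C=C/C=O | starting material
26 | malonic acid | OC(=O)CC(=O)O | starting material
27 | 2-[(2E,4E)-hexa-2,4-dien-1-ylidene]malonic acid | C/C=C/C=C/C=C(C(=O)O)C(=O)O | intermediate
28 | (2E,4E,6E)-octa-2,4,6-trienoic acid | C/C=C/C=C/C=C/C(=O)O | intermediate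
29 | (2E,4E,6E)-octa-2,4,6-trienoic 2,4,6-trichlorobenzoic anhydride | C/C=C/C=C/C=C/C(=O)OC(=O)c1c(Cl)cc(Cl)cc1Cl | intermediate
30 | tert-butyl 9α-hydroxy-6β-[(2E,4E,6E)-octa-2,4,6-trienoyloxy]-12-oxodrim-7-en-11-oate | C/C=C/C=C/C=C/C(=O)O[C@@H]1C=C(C=O)[C@](O)(C(=O)OC(C)(C)C)[C@@]2(C)CCCC(C)(C)[C@H]12 | intermediate
31 | ustusoic acid B, (5S,6R,9S,10S)-9-hydroxy-6-[(2E,4E,6E)-octa-2,4,6-trienoyloxy]-12-oxodrim-7-en-11-oic acid | C/C=C/C=C/C=C/C(=O)O[C@@H]1C=C(C=O)[C@](O)(C(=O)O)[C@@]2(C)CCCC(C)(C)[C@H]12 | target

Total step count: 21. Longest linear sequence: 20 steps (steps 1–18, 20 and 21).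

Steps most likely to fail

**Step 10** (bears the label). Several processes may go wrong:
- slow ionisation of the crowded Z-carbonate;
- drift of the anti allyl complex to the syn form, which cannot cyclise and is then lost to intermolecular O-allylation;
- competing bond formation at C6;
- weak discrimination between the two diastereomeric allyl complexes.

The fallback uses known chemistry: base-induced intramolecular C-alkylation of a phenoxide (alkylative dearomatisation), followed by resolution. It sets out from 12. MsCl and Et3N in THF at 0 °C should give the allylic mesylate F1, which LiCl in DMF converts in the same flask into the Z-allylic chloride F2. Bu4NF in dilute THF removes the silyl group to give the chloro phenol F3 as its phenoxide. This displaces chloride through C10 without any metal and without a syn/anti question, and should give the racemic dienone F4. Preparative chromatography on a chiral stationary phase then separates the (S)-enantiomer, and the route is rejoined at 15.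

**Step 12.** The ylide may add sluggishly to a carbonyl group shielded by C10 and the C8 methyl group, or it may add in a conjugate sense at C7. The cross-conjugated triene may also oligomerise or oxidise before it is hydrolysed. The fallback replaces olefination by carbonyl addition and dehydration, so that no triene is formed. It sets out from 16. MeLi in Et2O at −78 °C should add to C9 from the α-face to give the tertiary carbinol F5. Oxalic acid in wet THF hydrolyses the enol ether to the hydroxy enone F6, with C5 settling as 5α-H. Burgess reagent in toluene at 50 °C then eliminates towards C11, the only carbon next to C9 that carries hydrogen, and the route is rejoined at 18.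

**Step 18.** The selenium reagent may engage the free allylic carbinol at C6, by oxidation back to the enone or by allylic transposition. The deactivated, crowded alkene may react too slowly, or the acidic medium at 80 °C may erode the tert-butyl ester. The fallback moves the C12 oxidation to the enone stage, where no carbinol C–H is present, and corrects the oxidation levels afterwards. It sets out from 22. SeO2 in refluxing dioxane (γ-oxidation of a β-methyl enone through its dienol) should give the keto aldehyde F7. NaBH4/CeCl3·7H2O in MeOH reduces both carbonyl groups, C6 with the same facial bias as in step 17, to the triol ester F8. TEMPO (cat.)/PhI(OAc)2 in CH2Cl2 then re-oxidises only the unhindered primary allylic alcohol at C12, and the route is rejoined at 24.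

Further compounds
F1 | step 10 | (Z)-4-[3-(tert-butyldimethylsilyloxy)-6-methoxy-2,4-dimethylphenyl]-4-methylpent-2-en-1-yl methanesulfonate | CS(=O)(=O)OC/C=C\C(C)(C)c1c(OC)cc(C)c(O[Si](C)(C)C(C)(C)C)c1C
F2 | step 10 | tert-butyl{3-[(Z)-5-chloro-2-methylpent-3-en-2-yl]-4-methoxy-2,6-dimethylphenoxy}dimethylsilane | ClC/C=C\C(C)(C)c1c(OC)cc(C)c(O[Si](C)(C)C(C)(C)C)c1C
F3 | step 10 | 3-[(Z)-5-chloro-2-methylpent-3-en-2-yl]-4-methoxy-2,6-dimethylphenol | ClC/C=C\C(C)(C)c1c(OC)cc(C)c(O)c1C
F4 | step 10 | (±)-4-methoxy-2,5,5,8a-tetramethyl-8,8a-dihydronaphthalen-1(5H)-one | COC1=C2C(C)(C)C=CCC2(C)C(=O)C(C)=C1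
F5 | step 12 | 6-methoxydrima-5,7-dien-9β-ol (9α-methyl = C11, 10β-methyl) | COC1=C2C(C)(C)CCC[C@]2(C)[C@](O)(C)C(C)=C1
F6 | step 12 | 9β-hydroxydrim-7-en-6-one (C11 at 9α, 5α-H) | O=C1C=C(C)[C@@](O)(C)[C@@]2(C)CCCC(C)(C)[C@H]12
F7 | step 18 | tert-butyl 9α-hydroxy-6,12-dioxodrim-7-en-11-oate | O=C1C=C(C=O)[C@](O)(C(=O)OC(C)(C)C)[C@@]2(C)CCCC(C)(C)[C@H]12
F8 | step 18 | tert-butyl 6β,9α,12-trihydroxydrim-7-en-11-oate | O[C@@H]1C=C(CO)[C@](O)(C(=O)OC(C)(C)C)[C@@]2(C)CCCC(C)(C)[C@H]12
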